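**Retrosynthetic overview**

1. The side chain is numbered C1 (benzylic CH2) to C15 (CMe2), and the oxolane is O–C12–C13–C14–C15. The last disconnections are Ar–C1 (aryl Grignard plus allylic bromide) and C4–C5 (catalytic asymmetric vinylogous Mukaiyama aldol on a C5 enal, which also gives the 2E enoate and the 5R carbinol).
2. C5–C12 is the unchanged E,E-geranyl unit of geraniol; its terminal E-methyl group is oxidized to the C12 aldehyde.
3. The oxolane is cut at C12–C13 (retro-Petasis–Ferrier). It is made by skeletal rearrangement of a 4-methylidene-1,3-dioxolane: the acetal of the C12 enal with 2-hydroxyisobutyric acid (ring O, C14, C15, both methyls), after methylenation of the lactone carbonyl (C13).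
4. The feature that allows this: ring O–C12–C13–C14–O is a cyclized aldol (1,3-dioxygen) pattern, C15 is a gem-dimethyl carbinol carbon, and C12 is allylic to C10=C11. A conjugated oxocarbenium ion at C12 therefore forms easily and C12–C13 can be made from an enolate at C13=C14.
5. Ring order: temporary dioxolanone (step 4), then the oxolane (step 6); the arene is bought and attached in step 17. C12 is formed racemic; the catalyst-controlled reduction of step 7 sets C14 and turns the C12 enantiomers into separable cis/trans diastereomers.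

Key step: step 6

Remark on the chemistry: silyl dienol ether 16 is used as the mixture of ketene-acetal double-bond isomers obtained on silylation; the open transition state of step 12 makes this geometry irrelevant.

**Route**

Step 1
Reactants: 1 geraniol
Product: 2 geranyl tert-butyldimethylsilyl ether
Conditions: tBuMe2SiCl, imidazole, DMF, 0 °C to rt
Reagents that add atoms: tert-butyldimethylsilyl chloride CC(C)(C)[Si](C)(C)Cl
Why: Routine silylation of the primary allylic alcohol; a silyl ether rather than an ester is used so that the oxygen function survives the carbonyl methylenation of step 5 and the Lewis acids of steps 4 and 6.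

Step 2
Reactants: 2 geranyl tert-butyldimethylsilyl ether
Product: 4 (2E,6E)-8-[(tert-butyldimethylsilyl)oxy]-2,6-dimethylocta-2,6-dienal, via allylic alcohol 3 (not isolated)
Conditions: SeO2 (cat.), t-BuOOH, salicylic acid (cat.), CH2Cl2, rt; filtration, then MnO2, CH2Cl2, rt
Reagents that add atoms: selenium dioxide O=[Se]=O (oxygen carrier); tert-butyl hydroperoxide CC(C)(C)OO (terminal oxygen source)
Why: SeO2-catalysed allylic oxidation (ene reaction followed by [2,3]-sigmatropic shift) attacks the E-methyl group of the terminal, most electron-rich trisubstituted alkene with retention of the E geometry, and MnO2 then converges the allylic alcohol/aldehyde mixture on the E-enal without touching the silyl ether.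

Step 3
Reactants: 5 2-hydroxy-2-methylpropanoic acid
Product: 6 trimethylsilyl 2-methyl-2-[(trimethylsilyl)oxy]propanoate
Conditions: (Me3Si)2NH, Me3SiCl (cat.), neat, 80 °C; distillation
Reagents that add atoms: hexamethyldisilazane C[Si](C)(C)N[Si](C)(C)C
Why: Exhaustive silylation with hexamethyldisilazane gives the volatile bis-silyl derivative needed for an aprotic, water-free acetalization.

Step 4
Reactants: 4 (2E,6E)-8-[(tert-butyldimethylsilyl)oxy]-2,6-dimethylocta-2,6-dienal; 6 trimethylsilyl 2-methyl-2-[(trimethylsilyl)oxy]propanoate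
Product: 7 racemic 2-alkenyl-5,5-dimethyl-1,3-dioxolan-4-one
Conditions: Me3SiOTf (cat.), CH2Cl2, −78 °C; pyridine quench
Reagents that add atoms: none
Why: Silyl-triflate-catalysed acetalization of an aldehyde with a bis-silylated hydroxy acid (driven by formation of hexamethyldisiloxane) closes the dioxolanone at −78 °C without conjugate addition or olefin migration; the acetal carbon is formed as a racemate, which is irrelevant because this centre is ionized in step 6.

Step 5
Reactants: 7 racemic 2-alkenyl-5,5-dimethyl-1,3-dioxolan-4-one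
Product: 8 racemic 2-alkenyl-5,5-dimethyl-4-methylidene-1,3-dioxolane
Conditions: Cp2TiMe2 (2.5 equiv), toluene/THF, 65 °C, dark; filtration through basic alumina
Reagents that add atoms: bis(cyclopentadienyl)dimethyltitanium Cp2TiMe2 C[Ti](C)(C1C=CC=C1)C1C=CC=C1
Why: Petasis methylenation (thermally generated Cp2Ti=CH2, oxatitanacyclobutane, cycloreversion) turns the lactone carbonyl into the exocyclic enol ether under non-acidic conditions that leave the acetal, the silyl ether and both trisubstituted alkenes intact.

Step 6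
Reactants: 8 racemic 2-alkenyl-5,5-dimethyl-4-methylidene-1,3-dioxolane
Product: 10 racemic 5-alkenyl-2,2-dimethyloxolan-3-one, via oxocarbenium aluminium enolate 9 (not isolated)
Conditions: Me2AlCl (1.5 equiv), CH2Cl2, −78 to −30 °C; aqueous work-up
Reagents that add atoms: dimethylaluminium chloride C[Al](C)Cl (retained only in intermediate 9)
Why: Petasis–Ferrier rearrangement: Me2AlCl binds the enol-ether oxygen of 8, the acetal C–O bond to that oxygen ionizes, and the resulting aluminium enolate, still tethered through O–CMe2 to an E-configured, allyl-conjugated oxocarbenium ion (9), adds through its methylene carbon to the oxocarbenium carbon, which forges C12–C13 and turns the 1,3-dioxolane skeleton into the oxolan-3-one. The closest known reactions are the Lewis-acid-mediated rearrangements of 4-methylidene-1,3-dioxolanes to oxolan-3-ones and -ols and of 4-methylidene-1,3-dioxanes to oxan-4-ones. The oxolane closes in a 5-(enolendo)-endo-trig mode, which is feasible because the electrophile is an oxocarbenium ion that can rotate into overlap with the enolate held three atoms away. The new stereocentre C12 is created on a planar cation in a substrate without any other stereocentre, so it is deliberately formed as a racemate and is sorted by the catalyst-controlled reduction of step 7. The step needs recombination at carbon rather than at oxygen (O-recombination only regenerates 8, C–C bond formation is irreversible), 1,2- rather than vinylogous attack (only the five-membered closure is within reach of the tether) and retention of both E alkenes (the conjugated cation keeps the thermodynamically preferred E geometry and the distal trisubstituted alkene cannot reach the cation through a favourable ring size), all of which are secured by the short tether and the 2-methylalkenyl substituent.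

Step 7
Reactants: 10 racemic 5-alkenyl-2,2-dimethyloxolan-3-one
Product: 11 (3S,5S)-5-alkenyl-2,2-dimethyloxolan-3-ol (cis)
Conditions: (R)-2-methyl-CBS-oxazaborolidine [(3aR)-1-methyl-3,3-diphenyltetrahydro-1H,3H-pyrrolo[1,2-c][1,3,2]oxazaborole] (0.3 equiv), catecholborane, toluene, −78 °C; MeOH, aqueous work-up; chromatography
Reagents that add atoms: none
Why: Corey–Bakshi–Shibata reduction is under catalyst control (quaternary C2 as the large and the C4 methylene as the small ketone substituent) and with the (R)-catalyst should deliver the 3S carbinol from both enantiomers of 10, so that the 5S ketone gives cis-(3S,5S)-11 (matched with the intrinsic hydride attack anti to the C5 substituent) while the 5R ketone gives the trans-(3S,5R) diastereomer, which is removed by chromatography; catecholborane at −78 °C avoids hydroboration of the alkenes.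

Step 8
Reactants: 11 (3S,5S)-5-alkenyl-2,2-dimethyloxolan-3-ol (cis)
Product: 12 (3S,5S)-5-[(2E,6E)-8-hydroxy-6-methylocta-2,6-dien-2-yl]-2,2-dimethyloxolan-3-ol
Conditions: HF·pyridine, pyridine, THF, 0 °C
Reagents that add atoms: none
Why: Buffered fluoride cleaves the single (primary allylic) silyl ether while the allylic ring ether and the alkenes are not affected.

Step 9
Reactants: 12 (3S,5S)-5-[(2E,6E)-8-hydroxy-6-methylocta-2,6-dien-2-yl]-2,2-dimethyloxolan-3-ol
Product: 13 (2E,6E)-7-[(2S,4S)-4-hydroxy-5,5-dimethyloxolan-2-yl]-3-methylocta-2,6-dienal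
Conditions: MnO2, CH2Cl2, rt
Reagents that add atoms: none
Why: MnO2 oxidizes only the allylic primary alcohol, leaving the saturated, hindered ring carbinol and the E geometry untouched.

Step 10
Reactants: 13 (2E,6E)-7-[(2S,4S)-4-hydroxy-5,5-dimethyloxolan-2-yl]-3-methylocta-2,6-dienal
Product: 14 (2E,6E)-7-[(2S,4S)-5,5-dimethyl-4-[(triethylsilyl)oxy]oxolan-2-yl]-3-methylocta-2,6-dienal
Conditions: Et3SiCl, imidazole, DMAP (cat.), DMF, rt
Reagents that add atoms: triethylsilyl chloride CC[Si](Cl)(CC)CC
Why: Standard silylation of the remaining secondary hydroxyl (slow but clean next to the quaternary carbon) gives a triethylsilyl ether that survives steps 12 to 18 and is removed together with the aryl silyl ether at the end.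

Step 11
Reactants: 15 ethyl 3-methylbut-2-enoate
Product: 16 tert-butyl[(1-ethoxy-3-methylbuta-1,3-dien-1-yl)oxy]dimethylsilane
Conditions: LiN(iPr)2 (commercial solution), THF, −78 °C; then tBuMe2SiCl, DMPU, −78 °C to rt
Reagents that add atoms: tert-butyldimethylsilyl chloride CC(C)(C)[Si](C)(C)Cl
Why: Kinetic γ-deprotonation of the β,β-dimethyl enoate and O-silylation of the lithium dienolate give the silyl dienol ether, the vinylogous nucleophile for step 12.

Step 12
Reactants: 14 (2E,6E)-7-[(2S,4S)-5,5-dimethyl-4-[(triethylsilyl)oxy]oxolan-2-yl]-3-methylocta-2,6-dienal; 16 tert-butyl[(1-ethoxy-3-methylbuta-1,3-dien-1-yl)oxy]dimethylsilane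
Product: 17 ethyl (2E,5R,6E,10E)-5-hydroxy-trienoate carrying the silylated oxolane at C11
Conditions: SiCl4 (1.1 equiv), chiral bisphosphoramide (two N,N′-dimethyl-1,1′-binaphthyl-2,2′-diamine phosphoramide units joined by an N,N′-dimethylpentane-1,5-diamine tether; antipode selected for Re-face attack on the aldehyde; 5 mol%), iPr2NEt (cat.), CH2Cl2, −78 °C; aq. NaHCO3 work-up
Reagents that add atoms: none
Why: Vinylogous Mukaiyama aldol addition with a chiral Lewis-base-activated silicon Lewis acid: the aldehyde is bound to the chiral trichlorosilyl cation, the dienol ether attacks through its γ-carbon in an open transition state on the Re face, which sets 5R under catalyst control far from the ring stereocentres, and the s-trans diene gives the 2E enoate.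

Step 13
Reactants: 17 ethyl (2E,5R,6E,10E)-5-hydroxy-trienoate carrying the silylated oxolane at C11
Product: 18 (2E,5R,6E,10E)-triene-1,5-diol carrying the silylated oxolane at C11
Conditions: iBu2AlH (3.2 equiv), CH2Cl2, −78 °C; Rochelle salt work-up
Reagents that add atoms: none
Why: iBu2AlH reduces the conjugated ester to the E-allylic alcohol by 1,2-hydride delivery; silyl ether, ring ether and alkenes are inert and the secondary alkoxide simply consumes one equivalent.

Step 14
Reactants: 18 (2E,5R,6E,10E)-triene-1,5-diol carrying the silylated oxolane at C11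
Product: 20 (2E,5R,6E,10E)-1-bromo-trien-5-ol carrying the silylated oxolane at C11, via primary allylic mesylate 19 (not isolated)
Conditions: MsCl (1.05 equiv), Et3N, CH2Cl2, −40 °C; then LiBr, THF, −40 to 0 °C
Reagents that add atoms: methanesulfonyl chloride CS(=O)(=O)Cl (retained only in intermediate 19); lithium bromide [Li+].[Br-]
Why: At −40 °C the unhindered primary allylic hydroxyl is sulfonylated much faster than the secondary C5 hydroxyl, and bromide displaces the allylic mesylate in situ by SN2 with retention of the 2E geometry.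

Step 15
Reactants: 21 4-methoxy-2-methylphenol
Product: 22 2-bromo-4-methoxy-6-methylphenol
Conditions: N-bromosuccinimide, iPr2NH (cat.), CH2Cl2, 0 °C
Reagents that add atoms: N-bromosuccinimide O=C1CCC(=O)N1Br
Why: Amine-catalysed ortho-bromination of a phenol with N-bromosuccinimide; the only free position ortho to the hydroxyl is C6, so a single regioisomer is expected.

Step 16
Reactants: 22 2-bromo-4-methoxy-6-methylphenol
Product: 23 (2-bromo-4-methoxy-6-methylphenoxy)(tert-butyl)dimethylsilane
Conditions: tBuMe2SiCl, imidazole, DMF, rt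
Reagents that add atoms: tert-butyldimethylsilyl chloride CC(C)(C)[Si](C)(C)Cl
Why: Silylation of the hindered phenol masks the acidic proton for the Grignard step and gives a group removable by fluoride at the end.

Step 17
Reactants: 23 (2-bromo-4-methoxy-6-methylphenoxy)(tert-butyl)dimethylsilane; 20 (2E,5R,6E,10E)-1-bromo-trien-5-ol carrying the silylated oxolane at C11
Product: 25 (2E,5R,6E,10E)-1-aryl-trien-5-ol with aryl and C14 silyl ethers, via arylmagnesium bromide 24 (not isolated)
Conditions: 23, Mg turnings (activated), THF, 40 °C; then 20 (0.43 equiv relative to 24), Li2CuCl4 (5 mol%), THF, −30 to 0 °C; aq. NH4Cl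
Reagents that add atoms: magnesium [Mg] (retained only in intermediate 24)
Why: Li2CuCl4-catalysed coupling of an aryl Grignard reagent with a primary allylic bromide takes place at the unhindered α-carbon (the γ-carbon is fully substituted) with retention of the 2E geometry, the first equivalent of 24 being consumed by the C5 hydroxyl, whose magnesium alkoxide is inert.

Step 18
Reactants: 25 (2E,5R,6E,10E)-1-aryl-trien-5-ol with aryl and C14 silyl ethers
Product: 26 (2E,5R,6E,10E)-1-aryl-trien-5-yl acetate with aryl and C14 silyl ethers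
Conditions: Ac2O, pyridine, DMAP (cat.), CH2Cl2, 0 °C
Reagents that add atoms: acetic anhydride CC(=O)OC(C)=O
Why: Acetylation of the only free hydroxyl (C5) under nucleophilic catalysis; phenol and C14 hydroxyl are still silylated, which secures the site selectivity.

Step 19
Reactants: 26 (2E,5R,6E,10E)-1-aryl-trien-5-yl acetate with aryl and C14 silyl ethers
Product: 27 CNP0148147.2
Conditions: Et3N·3HF, THF, rt
Reagents that add atoms: none
Why: Amine-buffered hydrogen fluoride removes the aryl and the secondary silyl ether in one operation without ionizing the allylic acetate or the allylic ring ether and without acyl migration, and liberates the target.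

**Compound list**

1 | geraniol, (2E)-3,7-dimethylocta-2,6-dien-1-ol | CC(C)=CCC/C(C)=C/CO | starting material
2 | tert-butyl{[(2E)-3,7-dimethylocta-2,6-dien-1-yl]oxy}dimethylsilane | CC(C)=CCC/C(C)=C/CO[Si](C)(C)C(C)(C)C | intermediate
3 | (2E,6E)-8-[(tert-butyldimethylsilyl)oxy]-2,6-dimethylocta-2,6-dien-1-ol | OC/C(C)=C/CC/C(C)=C/CO[Si](C)(C)C(C)(C)C | intermediate
4 | (2E,6E)-8-[(tert-butyldimethylsilyl)oxy]-2,6-dimethylocta-2,6-dienal | O=C/C(C)=C/CC/C(C)=C/CO[Si](C)(C)C(C)(C)C | intermediate
5 | 2-hydroxy-2-methylpropanoic acid (2-hydroxyisobutyric acid) | CC(C)(O)C(=O)O | starting material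
6 | trimethylsilyl 2-methyl-2-[(trimethylsilyl)oxy]propanoate | CC(C)(O[Si](C)(C)C)C(=O)O[Si](C)(C)C | intermediate
7 | racemic 2-[(2E,6E)-8-[(tert-butyldimethylsilyl)oxy]-6-methylocta-2,6-dien-2-yl]-5,5-dimethyl-1,3-dioxolan-4-one | CC1(C)OC(OC1=O)/C(C)=C/CC/C(C)=C/CO[Si](C)(C)C(C)(C)C | intermediate
8 | racemic 2-[(2E,6E)-8-[(tert-butyldimethylsilyl)oxy]-6-methylocta-2,6-dien-2-yl]-5,5-dimethyl-4-methylidene-1,3-dioxolane | CC1(C)OC(OC1=C)/C(C)=C/CC/C(C)=C/CO[Si](C)(C)C(C)(C)C | intermediate
9 | ring-opened zwitterion of 8: chlorodimethylaluminate enolate of the 3-methylbutan-2-one unit, O-linked at C3 as oxocarbenium ion to the (2E,6E)-dienyl aldehyde carbon | C=C(O[Al-](C)(C)Cl)C(C)(C)[O+]=C/C(C)=C/CC/C(C)=C/CO[Si](C)(C)C(C)(C)C | intermediate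
10 | racemic 5-[(2E,6E)-8-[(tert-butyldimethylsilyl)oxy]-6-methylocta-2,6-dien-2-yl]-2,2-dimethyloxolan-3-one | CC1(C)OC(CC1=O)/C(C)=C/CC/C(C)=C/CO[Si](C)(C)C(C)(C)C | intermediate
11 | (3S,5S)-5-[(2E,6E)-8-[(tert-butyldimethylsilyl)oxy]-6-methylocta-2,6-dien-2-yl]-2,2-dimethyloxolan-3-ol | CC(C)(C)[Si](C)(C)OC/C=C(\C)CC/C=C(\C)[C@@H]1C[C@H](O)C(C)(C)O1 | intermediate
12 | (3S,5S)-5-[(2E,6E)-8-hydroxy-6-methylocta-2,6-dien-2-yl]-2,2-dimethyloxolan-3-ol | OC/C=C(\C)CC/C=C(\C)[C@@H]1C[C@H](O)C(C)(C)O1 | intermediate
13 | (2E,6E)-7-[(2S,4S)-4-hydroxy-5,5-dimethyloxolan-2-yl]-3-methylocta-2,6-dienal | O=C/C=C(\C)CC/C=C(\C)[C@@H]1C[C@H](O)C(C)(C)O1 | intermediate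
14 | (2E,6E)-7-[(2S,4S)-5,5-dimethyl-4-[(triethylsilyl)oxy]oxolan-2-yl]-3-methylocta-2,6-dienal | O=C/C=C(\C)CC/C=C(\C)[C@@H]1C[C@H](O[Si](CC)(CC)CC)C(C)(C)O1 | intermediate
15 | ethyl 3-methylbut-2-enoate | CCOC(=O)C=C(C)C | starting material
16 | tert-butyl[(1-ethoxy-3-methylbuta-1,3-dien-1-yl)oxy]dimethylsilane (mixture of ketene-acetal double-bond isomers) | C=C(C)C=C(OCC)O[Si](C)(C)C(C)(C)C | intermediate
17 | ethyl (2E,5R,6E,10E)-11-[(2S,4S)-5,5-dimethyl-4-[(triethylsilyl)oxy]oxolan-2-yl]-5-hydroxy-3,7-dimethyldodeca-2,6,10-trienoate | CCOC(=O)/C=C(\C)C[C@@H](O)/C=C(\C)CC/C=C(\C)[C@@H]1C[C@H](O[Si](CC)(CC)CC)C(C)(C)O1 | intermediate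
18 | (2E,5R,6E,10E)-11-[(2S,4S)-5,5-dimethyl-4-[(triethylsilyl)oxy]oxolan-2-yl]-3,7-dimethyldodeca-2,6,10-triene-1,5-diol | OC/C=C(\C)C[C@@H](O)/C=C(\C)CC/C=C(\C)[C@@H]1C[C@H](O[Si](CC)(CC)CC)C(C)(C)O1 | intermediate
19 | (2E,5R,6E,10E)-11-[(2S,4S)-5,5-dimethyl-4-[(triethylsilyl)oxy]oxolan-2-yl]-5-hydroxy-3,7-dimethyldodeca-2,6,10-trien-1-yl methanesulfonate | CS(=O)(=O)OC/C=C(\C)C[C@@H](O)/C=C(\C)CC/C=C(\C)[C@@H]1C[C@H](O[Si](CC)(CC)CC)C(C)(C)O1 | intermediate
20 | (2E,5R,6E,10E)-1-bromo-11-[(2S,4S)-5,5-dimethyl-4-[(triethylsilyl)oxy]oxolan-2-yl]-3,7-dimethyldodeca-2,6,10-trien-5-ol | BrC/C=C(\C)C[C@@H](O)/C=C(\C)CC/C=C(\C)[C@@H]1C[C@H](O[Si](CC)(CC)CC)C(C)(C)O1 | intermediate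
21 | 4-methoxy-2-methylphenol | COc1ccc(O)c(C)c1 | starting material
22 | 2-bromo-4-methoxy-6-methylphenol | COc1cc(C)c(O)c(Br)c1 | intermediate
23 | (2-bromo-4-methoxy-6-methylphenoxy)(tert-butyl)dimethylsilane | COc1cc(C)c(O[Si](C)(C)C(C)(C)C)c(Br)c1 | intermediate
24 | {2-[(tert-butyldimethylsilyl)oxy]-5-methoxy-3-methylphenyl}magnesium bromide | COc1cc(C)c(O[Si](C)(C)C(C)(C)C)c([Mg]Br)c1 | intermediate
25 | (2E,5R,6E,10E)-1-{2-[(tert-butyldimethylsilyl)oxy]-5-methoxy-3-methylphenyl}-11-[(2S,4S)-5,5-dimethyl-4-[(triethylsilyl)oxy]oxolan-2-yl]-3,7-dimethyldodeca-2,6,10-trien-5-ol | COc1cc(C)c(O[Si](C)(C)C(C)(C)C)c(C/C=C(\C)C[C@@H](O)/C=C(\C)CC/C=C(\C)[C@@H]2C[C@H](O[Si](CC)(CC)CC)C(C)(C)O2)c1 | intermediate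
26 | (2E,5R,6E,10E)-1-{2-[(tert-butyldimethylsilyl)oxy]-5-methoxy-3-methylphenyl}-11-[(2S,4S)-5,5-dimethyl-4-[(triethylsilyl)oxy]oxolan-2-yl]-3,7-dimethyldodeca-2,6,10-trien-5-yl acetate | COc1cc(C)c(O[Si](C)(C)C(C)(C)C)c(C/C=C(\C)C[C@@H](OC(C)=O)/C=C(\C)CC/C=C(\C)[C@@H]2C[C@H](O[Si](CC)(CC)CC)C(C)(C)O2)c1 | intermediate
27 | CNP0148147.2, (2E,5R,6E,10E)-1-(2-hydroxy-5-methoxy-3-methylphenyl)-11-[(2S,4S)-4-hydroxy-5,5-dimethyloxolan-2-yl]-3,7-dimethyldodeca-2,6,10-trien-5-yl acetate | COc1cc(C)c(O)c(C/C=C(\C)C[C@H](/C=C(\C)CC/C=C(\C)[C@@H]2C[C@H](O)C(C)(C)O2)OC(C)=O)c1 | target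

**Summary**

Total step count: 19 steps.
Longest linear sequence: 15 steps (steps 1, 2, 4 to 10, 12 to 14, 17 to 19, from geraniol).

**Three steps most likely to fail**

Step 6. The oxocarbenium/enolate pair may separate and be hydrolysed, or the acid-labile enol acetal may hydrolyse before it ionizes, instead of recombining at carbon. The fallback sets out from enal 4 and comes back at ketone 10. The dilithium dianion of commercial 3-hydroxy-3-methylbutan-2-one (LiN(iPr)2, THF, −78 °C) should add 1,2 to 4 to give the racemic dihydroxy ketone (6E,10E)-12-[(tert-butyldimethylsilyl)oxy]-2,5-dihydroxy-2,6,10-trimethyldodeca-6,10-dien-3-one F1. Catalytic camphorsulfonic acid in CH2Cl2 should then ionize the allylic secondary hydroxyl, and the tertiary hydroxyl captures the allyl cation at the carbinol carbon to close the five-membered ring. This aldol plus cycloetherification replaces the rearrangement and gives 10.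

Step 7. The mismatched 5R ketone may leak into the cis series under incomplete catalyst control, which would lower the enantiomeric purity of 11. The fallback sets out from 10 and comes back at 11. Substrate-controlled reduction with LiBH(sBu)3 (THF, −78 °C, hydride anti to the C5 substituent) should give the racemic cis alcohol F2. Acylative kinetic resolution with Candida antarctica lipase B and vinyl acetate should, by the empirical rule for secondary alcohols (quaternary side as the large group), acetylate the 3R,5R enantiomer to the (3R,5R)-acetate F3 and leave (3S,5S)-11, which is separated by chromatography.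

Step 12. Facial selectivity may be insufficient, or the dienol ether may attack through its α-carbon rather than its γ-carbon. The fallback sets out from 14 and 16 and comes back at 17. An achiral vinylogous Mukaiyama aldol addition promoted by BF3·OEt2 (CH2Cl2, −78 °C) should give the C5-epimeric hydroxy esters F4. Dess–Martin periodinane oxidizes both epimers to the single enone ester F5. Reduction with (S)-2-methyl-CBS-oxazaborolidine and catecholborane (alkenyl as the large group) should install 5R and return 17, so that the stereocentre is set by ketone reduction instead of C–C bond formation.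

**Further compounds**

F1 | step 6 | racemic (6E,10E)-12-[(tert-butyldimethylsilyl)oxy]-2,5-dihydroxy-2,6,10-trimethyldodeca-6,10-dien-3-one | CC(C)(O)C(=O)CC(O)/C(C)=C/CC/C(C)=C/CO[Si](C)(C)C(C)(C)C
F2 | step 7 | racemic cis-5-[(2E,6E)-8-[(tert-butyldimethylsilyl)oxy]-6-methylocta-2,6-dien-2-yl]-2,2-dimethyloxolan-3-ol (3S,5S and 3R,5R) | CC(C)(C)[Si](C)(C)OC/C=C(\C)CC/C=C(\C)[C@@H]1C[C@H](O)C(C)(C)O1.CC(C)(C)[Si](C)(C)OC/C=C(\C)CC/C=C(\C)[C@H]1C[C@@H](O)C(C)(C)O1
F3 | step 7 | (3R,5R)-5-[(2E,6E)-8-[(tert-butyldimethylsilyl)oxy]-6-methylocta-2,6-dien-2-yl]-2,2-dimethyloxolan-3-yl acetate | CC(C)(C)[Si](C)(C)OC/C=C(\C)CC/C=C(\C)[C@H]1C[C@@H](OC(C)=O)C(C)(C)O1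
F4 | step 12 | ethyl (2E,5RS,6E,10E)-11-[(2S,4S)-5,5-dimethyl-4-[(triethylsilyl)oxy]oxolan-2-yl]-5-hydroxy-3,7-dimethyldodeca-2,6,10-trienoate (C5 epimers) | CCOC(=O)/C=C(\C)CC(O)/C=C(\C)CC/C=C(\C)[C@@H]1C[C@H](O[Si](CC)(CC)CC)C(C)(C)O1
F5 | step 12 | ethyl (2E,6E,10E)-11-[(2S,4S)-5,5-dimethyl-4-[(triethylsilyl)oxy]oxolan-2-yl]-3,7-dimethyl-5-oxododeca-2,6,10-trienoate | CCOC(=O)/C=C(\C)CC(=O)/C=C(\C)CC/C=C(\C)[C@@H]1C[C@H](O[Si](CC)(CC)CC)C(C)(C)O1
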